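**Assumption:** 2,3,5-tri-O-benzyl-D-arabinofuranose and (R)-5-(hydroxymethyl)dihydrofuran-2(3H)-one (the D-glutamic-acid-derived lactone) are treated as catalogue starting materials.

Numbering used for the target: ring C2 (CH2OH), C3, C4, C5 (side chain); side chain C1'–C13'. Target configuration: 2R,3R,4R,5R,1'R,10'S.

## Retrosynthetic overview

1. Target ⇐ global hydrogenolysis (3 × OBn and N–O) of an N-hydroxy tri-O-benzyl triol.
2. That triol ⇐ chelation-controlled hydride reduction of an α-(N-hydroxyamino) ketone (sets C1'), with the γ-lactone reduced to the C10'/C13' diol in the same pot.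
3. Ketone ⇐ C5–C1' disconnection: visible-light hydroacylation of a cyclic nitrone by a lactone-aldehyde (acyl radical adds anti to the neighbouring OBn and sets C5).
4. Nitrone ⇐ 2,3,5-tri-O-benzyl-D-arabinofuranose by double inversion at C4. This oxime N-alkylation is the only ring construction (the pyrrolidine).
5. Aldehyde ⇐ ozonolysis and cuprate alkylation of the (R)-hydroxymethyl-butyrolactone tosylate. The lactone ring is bought, carries C10', and is opened only at the reduction stage.

## Route

**Step 1**
Reactants: 1, 2,3,5-tri-O-benzyl-D-arabinofuranose; 2, O-(tert-butyldiphenylsilyl)hydroxylamine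
Product: 3, (2R,3R,4R)-2,3,5-tris(benzyloxy)-4-hydroxypentanal O-TBDPS oxime (open chain, D-arabino, E/Z mixture)
Conditions: TBDPSONH2, PPTS (cat.), MgSO4, toluene, 90 °C
Reagents that add atoms: compound 2, TBDPSONH2, CC(C)(C)[Si](ON)(c1ccccc1)c1ccccc1
Why: Oxime-ether condensation opens the hemiacetal and leaves C4–OH as the only free hydroxyl; no stereocentre is touched.

**Step 2**
Reactants: 3, O-TBDPS oxime
Product: 4, (2R,3S,4S)-2,3,5-tris(benzyloxy)-4-iodopentanal O-TBDPS oxime (L-xylo; C4 inverted)
Conditions: I2, PPh3, imidazole, toluene, 80 °C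
Reagents that add atoms: iodine, II
Why: Appel (Garegg–Samuelsson) iodination of the secondary alcohol proceeds by SN2 with inversion at C4.

**Step 3**
Reactants: 4, iodide
Product: 5, (2R,3R,4R)-3,4-bis(benzyloxy)-2-[(benzyloxy)methyl]-3,4-dihydro-2H-pyrrole 1-oxide (D-arabino cyclic nitrone)
Conditions: TBAF, THF, rt → 50 °C
Reagents that add atoms: none
Why: Fluoride desilylation releases the oximate, which closes by 5-exo-tet N-alkylation (SN2, second inversion, net retention at C4) to form the pyrrolidine ring as the nitrone.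

**Step 4**
Reactants: 6, (R)-5-(hydroxymethyl)dihydrofuran-2(3H)-one
Product: 7, [(2R)-5-oxotetrahydrofuran-2-yl]methyl 4-methylbenzenesulfonate
Conditions: TsCl, pyridine, CH2Cl2, 0 °C
Reagents that add atoms: tosyl chloride, Cc1ccc(cc1)S(Cl)(=O)=O
Why: Standard sulfonylation of the primary alcohol; the stereocentre is untouched.

**Step 5**
Reactants: 7, tosylate; 8, 9-bromonon-1-ene
Product: 9, (S)-5-(dec-9-en-1-yl)dihydrofuran-2(3H)-one
Conditions: 8, Mg, THF; CuBr·SMe2 (0.5 equiv per RMgBr), −40 °C; then 7, −40 → −20 °C
Reagents that add atoms: none beyond compound 8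
Why: Gilman-type dialkylcuprate SN2 displacement of the primary tosylate is faster than lactone addition at low temperature; the stereocentre is not involved (R → S is a CIP priority change only) and becomes C10'.

**Step 6**
Reactants: 9, alkenyl lactone
Product: 10, 9-[(2S)-5-oxotetrahydrofuran-2-yl]nonanal
Conditions: O3, CH2Cl2, −78 °C; then PPh3
Reagents that add atoms: ozone, O=[O+][O-]
Why: Ozonolysis with reductive work-up cleaves the terminal alkene to the aldehyde (C1') and leaves the lactone intact.

**Step 7**
Reactants: 5, D-arabino nitrone (1.0 equiv); 10, lactone-aldehyde (1.5 equiv)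
Product: 11, 1-[(2S,3R,4R,5R)-3,4-bis(benzyloxy)-5-[(benzyloxy)methyl]-1-hydroxypyrrolidin-2-yl]-9-[(2S)-5-oxotetrahydrofuran-2-yl]nonan-1-one
Conditions: [Ir(dF(CF3)ppy)2(dtbbpy)]PF6 (1 mol %), quinuclidine (20 mol %), degassed MeCN, 450 nm LEDs, rt; crude product kept under Ar and taken directly into step 8
Reagents that add atoms: none
Why: Proposed new method: excited Ir(III) oxidises quinuclidine to its radical cation, which abstracts the hydridic aldehyde C–H of 10 (polarity-matched HAT, preferred over benzylic ether C–H). The nucleophilic acyl radical is then trapped at the electrophilic nitrone carbon faster than a primary acyl radical decarbonylates, on the face anti to the adjacent OBn (and anti to the CH2OBn), which sets the all-trans C5 centre as polar additions to this nitrone do. Ir(II) reduces the resulting α-acyl aminoxyl radical and quinuclidinium protonates it, closing a redox-neutral, fully atom-economical cycle. The closest known reaction types are HAT-photocatalytic hydroacylation of electron-poor alkenes with aldehydes and photoredox alkyl-radical additions to nitrones; as far as I know, acyl-radical addition to a nitrone C=N has been used only for spin trapping and not preparatively.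

**Step 8**
Reactants: 11, α-(N-hydroxyamino) ketone lactone
Product: 12, (1R,10S)-1-[(2R,3R,4R,5R)-3,4-bis(benzyloxy)-5-[(benzyloxy)methyl]-1-hydroxypyrrolidin-2-yl]tridecane-1,10,13-triol
Conditions: Zn(BH4)2, Et2O–THF, −40 → 0 °C; then LiBH4, MeOH (cat.), THF, 0 °C → rt (one pot); Rochelle-salt work-up
Reagents that add atoms: none
Why: Cram-chelate reduction: the zinc aminoxide (N–O–Zn) binds the C1' carbonyl and holds C=O syn to N, so hydride enters from the C5–H side, away from ring C4, giving the anti (erythro) 1'R amino alcohol; LiBH4 then reduces the lactone to the 10,13-diol without touching N–O, the benzyl ethers or C10'.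

**Step 9**
Reactants: 12, N-hydroxy tri-O-benzyl triol
Product: 13, Broussonetine S, (2R,3R,4R,5R)-2-(hydroxymethyl)-5-[(1R,10S)-1,10,13-trihydroxytridecyl]pyrrolidine-3,4-diol
Conditions: H2 (1 atm), 10% Pd/C, MeOH–2 M aq. HCl, rt; then Dowex 50WX8 (H+), elute with aq. NH3
Reagents that add atoms: none
Why: Acidic catalytic hydrogenolysis removes the three benzyl ethers and cleaves the N–O bond in one operation; no stereocentre is affected.

## Compound list

1 | 2,3,5-tri-O-benzyl-D-arabinofuranose | OC1[C@@H](OCc2ccccc2)[C@H](OCc2ccccc2)[C@@H](COCc2ccccc2)O1 | starting material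
2 | O-(tert-butyldiphenylsilyl)hydroxylamine | CC(C)(C)[Si](ON)(c1ccccc1)c1ccccc1 | starting material
3 | (2R,3R,4R)-2,3,5-tris(benzyloxy)-4-hydroxypentanal O-TBDPS oxime | CC(C)(C)[Si](ON=C[C@@H](OCc1ccccc1)[C@H](OCc1ccccc1)[C@H](O)COCc1ccccc1)(c1ccccc1)c1ccccc1 | intermediate
4 | (2R,3S,4S)-2,3,5-tris(benzyloxy)-4-iodopentanal O-TBDPS oxime | CC(C)(C)[Si](ON=C[C@@H](OCc1ccccc1)[C@H](OCc1ccccc1)[C@@H](I)COCc1ccccc1)(c1ccccc1)c1ccccc1 | intermediate
5 | (2R,3R,4R)-3,4-bis(benzyloxy)-2-[(benzyloxy)methyl]-3,4-dihydro-2H-pyrrole 1-oxide | [O-][N+]1=C[C@@H](OCc2ccccc2)[C@H](OCc2ccccc2)[C@H]1COCc1ccccc1 | intermediate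
6 | (R)-5-(hydroxymethyl)dihydrofuran-2(3H)-one | OC[C@H]1CCC(=O)O1 | starting material
7 | [(2R)-5-oxotetrahydrofuran-2-yl]methyl tosylate | Cc1ccc(cc1)S(=O)(=O)OC[C@H]1CCC(=O)O1 | intermediate
8 | 9-bromonon-1-ene | BrCCCCCCCC=C | starting material
9 | (S)-5-(dec-9-en-1-yl)dihydrofuran-2(3H)-one | C=CCCCCCCCC[C@H]1CCC(=O)O1 | intermediate
10 | 9-[(2S)-5-oxotetrahydrofuran-2-yl]nonanal | O=CCCCCCCCC[C@H]1CCC(=O)O1 | intermediate
11 | 1-[(2S,3R,4R,5R)-3,4-bis(benzyloxy)-5-[(benzyloxy)methyl]-1-hydroxypyrrolidin-2-yl]-9-[(2S)-5-oxotetrahydrofuran-2-yl]nonan-1-one | O=C(CCCCCCCC[C@H]2CCC(=O)O2)[C@H]1N(O)[C@H](COCc3ccccc3)[C@@H](OCc3ccccc3)[C@@H]1OCc1ccccc1 | intermediate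
12 | (1R,10S)-1-[(2R,3R,4R,5R)-3,4-bis(benzyloxy)-5-[(benzyloxy)methyl]-1-hydroxypyrrolidin-2-yl]tridecane-1,10,13-triol | OCCC[C@@H](O)CCCCCCCC[C@@H](O)[C@H]1N(O)[C@H](COCc2ccccc2)[C@@H](OCc2ccccc2)[C@@H]1OCc1ccccc1 | intermediate
13 | Broussonetine S | OCCC[C@@H](O)CCCCCCCC[C@@H](O)[C@H]1N[C@H](CO)[C@@H](O)[C@@H]1O | target

## Summary

Total steps: 9. Longest linear sequence: 6 (steps 1–3, 7–9; the lactone branch, steps 4–6 then 7–9, is also 6).

Steps most likely to fail:

1. **Step 7 (proposed new photochemical nitrone hydroacylation).** Risks are trapping of a second acyl radical by the aminoxyl intermediate, the N–OH product acting as an H-donor and stalling turnover, and background HAT at benzylic ethers. Fallback (known chemistry, different approach): SmI2-mediated reductive nitrone–aldehyde cross-coupling of 5 with 10 in THF at −78 °C. This forms the C5–C1' bond directly at the carbinol level and bypasses the ketone; LiBH4 lactone reduction and step 9 then follow, with the C1' epimer ratio handled as in item 2.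

2. **Step 8 (C1' diastereoselectivity).** A competing chelate through the ring C4–OBn would give the 1'S epimer. Fallback: take the alcohol on to the N-Boc pyrrolidine (Zn/AcOH N–O cleavage, then Boc2O), mesylate C1'–OH, and let the carbamate displace it intramolecularly to form the bicyclic oxazolidinone with inversion at C1'; hydrolyse and debenzylate.

3. **Step 5 (cuprate displacement beside a lactone).** Risks are lactone attack and modest yield. Fallback: build 9 from (S)-epichlorohydrin instead: Cu-catalysed opening with non-8-enylmagnesium bromide, base closure to (S)-1,2-epoxydodec-11-ene, then malonate opening and decarboxylation to the same (S)-γ-lactone.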